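**Plan**

- Cuts: (1) the C2–C3 bond of the pyranone ring, giving an aryl diazomethyl ketone whose ortho oxygen carries a benzyl group; (2) the C6–CH2 bond to the catechol ring, giving an aryl iodide and a benzylic zinc reagent; (3) the C–I, O–Me and O–Bn bonds, back to 2',4',6'-trihydroxyacetophenone, with the benzylic bromide traced to 2,3-dihydroxybenzaldehyde.
- Enabling feature: C2 carries H, the phenyl ring B and the ring oxygen O1, so O1–C2 is an aryl benzyl ether less one hydrogen, and C3 lies alpha to the C4 ketone. A carbenoid at C3 and the OCH2Ph hydrogens are 1,6-related through C4, C4a, C8a and O1.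
- Forward: ring A is dibenzylated, iodinated ortho to the remaining chelated phenol and methylated; a Negishi coupling attaches the protected catechol-benzyl unit; diazo transfer follows; the pyranone ring is closed by C–H insertion, which turns one O-benzyl group into C2 and ring B; one Lewis-acid step removes all ethers.
- Stereochemistry: C2 (S) is the only stereocentre. It is set in the ring closure by a chiral dirhodium carboxylate that chooses between the two enantiotopic benzylic hydrogens, and no basic step follows.

Key step: step 9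

Assumption: the Rh2(PTTL)4 enantiomer is chosen to deliver the (2S) product, with the sense checked in a trial run.

**Route**

Step 1
Reactants: 1 2',4',6'-trihydroxyacetophenone
Product: 2 1-[2,4-bis(benzyloxy)-6-hydroxyphenyl]ethan-1-one
Conditions: BnBr (2.1 equiv), K2CO3, DMF, 0 °C → rt
Reagents that add atoms: benzyl bromide, BrCc1ccccc1
Why: Williamson etherification under chelation control should alkylate the para OH and one of the two equivalent ortho OH groups while the other stays hydrogen-bonded to the ketone, and the symmetry of 1 removes any regiochemical question.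

Step 2
Reactants: 2 1-[2,4-bis(benzyloxy)-6-hydroxyphenyl]ethan-1-one
Product: 3 1-[4,6-bis(benzyloxy)-2-hydroxy-3-iodophenyl]ethan-1-one
Conditions: NIS, CF3CO2H (cat.), MeCN, 0 °C → rt, dark
Reagents that add atoms: N-iodosuccinimide, O=C1CCC(=O)N1I
Why: Electrophilic aromatic iodination should go to the position ortho to the free phenol, which is less hindered than the position between the two benzyloxy groups and is the usual site of substitution in 2-hydroxy-4,6-dialkoxyacetophenones; this places the later C-benzyl group next to the oxygen that ends as the 5-OH.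

Step 3
Reactants: 3 1-[4,6-bis(benzyloxy)-2-hydroxy-3-iodophenyl]ethan-1-one
Product: 4 1-[4,6-bis(benzyloxy)-3-iodo-2-methoxyphenyl]ethan-1-one
Conditions: MeI, K2CO3, DMF, 40 °C
Reagents that add atoms: iodomethane, CI
Why: Williamson methylation of the chelated phenol caps this ortho oxygen with a group whose primary C–H bonds do not compete in the key step and which can later be cleaved by chelation to the C4 carbonyl.

Step 4
Reactants: 5 2,3-dihydroxybenzaldehyde
Product: 6 2,3-bis(benzyloxy)benzaldehyde
Conditions: BnBr (2.2 equiv), K2CO3, DMF, 60 °C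
Reagents that add atoms: benzyl bromide, BrCc1ccccc1
Why: Williamson bis-benzylation of the catechol is routine and gives ethers that survive organozinc, amide base and carbenoid chemistry.

Step 5
Reactants: 6 2,3-bis(benzyloxy)benzaldehyde
Product: 7 [2,3-bis(benzyloxy)phenyl]methanol
Conditions: NaBH4, MeOH/THF, 0 °C
Reagents that add atoms: none
Why: Borohydride reduction of an aryl aldehyde to the benzylic alcohol is chemoselective and leaves the benzyl ethers untouched.

Step 6
Reactants: 7 [2,3-bis(benzyloxy)phenyl]methanol
Product: 8 1,2-bis(benzyloxy)-3-(bromomethyl)benzene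
Conditions: PBr3, CH2Cl2, 0 °C
Reagents that add atoms: phosphorus tribromide, BrP(Br)Br
Why: Bromination through the phosphite ester and SN2 displacement by bromide is standard for alkoxy-substituted benzylic alcohols at low temperature.

Step 7
Reactants: 4 1-[4,6-bis(benzyloxy)-3-iodo-2-methoxyphenyl]ethan-1-one; 8 1,2-bis(benzyloxy)-3-(bromomethyl)benzene
Product: 10 1-{4,6-bis(benzyloxy)-3-[2,3-bis(benzyloxy)benzyl]-2-methoxyphenyl}ethan-1-one, via benzylic zinc bromide 9 (not isolated)
Conditions: 8, Zn dust (activated), LiCl, THF, rt; then 4, Pd(OAc)2 (cat.), SPhos (cat.), THF, rt → 50 °C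
Reagents that add atoms: none
Why: Negishi coupling, in which zinc inserts into the benzylic C–Br bond, the aryl iodide adds oxidatively to zerovalent palladium, and transmetalation and reductive elimination form the diarylmethane; the bulky biaryl phosphine should cope with the two ortho alkoxy groups and the organozinc tolerates the methyl ketone.

Step 8
Reactants: 10 1-{4,6-bis(benzyloxy)-3-[2,3-bis(benzyloxy)benzyl]-2-methoxyphenyl}ethan-1-one
Product: 12 1-{4,6-bis(benzyloxy)-3-[2,3-bis(benzyloxy)benzyl]-2-methoxyphenyl}-2-diazoethan-1-one, via trifluoroacetyl diketone 11 (not isolated)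
Conditions: LiN(SiMe3)2, THF, –78 °C; CF3CO2CH2CF3; then MsN3, Et3N, H2O (1 equiv), MeCN, rt
Reagents that add atoms: methanesulfonyl azide, CS(=O)(=O)N=[N+]=[N-]
Why: Detrifluoroacetylative Regitz diazo transfer, in which a Claisen-type trifluoroacetylation of the kinetic enolate activates the methyl group, the sulfonyl azide delivers N2 and the trifluoroacetyl group leaves on the sulfonamide; this avoids diazomethane and acts at the unhindered methyl carbon.

Step 9
Reactants: 12 1-{4,6-bis(benzyloxy)-3-[2,3-bis(benzyloxy)benzyl]-2-methoxyphenyl}-2-diazoethan-1-one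
Product: 13 (2S)-7-(benzyloxy)-6-[2,3-bis(benzyloxy)benzyl]-5-methoxy-2-phenyl-2,3-dihydro-4H-chromen-4-one
Conditions: Rh2(PTTL)4 (dirhodium tetrakis[N-phthaloyl-tert-leucinate], 1–2 mol %, enantiomer giving the (2S) product), CH2Cl2, 4 Å MS, –10 °C → rt, slow addition of 12
Reagents that add atoms: none
Why: Loss of N2 from 12 on the dirhodium centre should give an electrophilic rhodium carbenoid at the future C3, which inserts into one benzylic C–H bond of the ortho OCH2Ph group through a concerted, hydride-transfer-like three-centre transition state, that C–H bond being activated by both the ether oxygen and the phenyl ring. The closest known reaction type is the dirhodium carboxylate-catalysed intramolecular C–H insertion of 2-alkoxyaryl diazoketones to chroman-4-ones, including enantioselective versions with chiral carboxylate ligands. The pyranone ring closes as a 1,6-C–H insertion (ring atoms C3, C4, C4a, C8a, O1, C2), and a five-membered alternative does not exist because the 1,5-position is the ether oxygen itself. C2 is the only new stereocentre; its (S) configuration is controlled by the chiral catalyst, which selects one of the two enantiotopic benzylic hydrogens, and insertion proceeds with retention at carbon. The step needs site selectivity for OCH2Ph over the OCH3 group on the other ortho position, secured because a primary methyl C–H is far less reactive than a secondary, benzylic, oxygen-activated one, and chemoselectivity for insertion over oxonium ylide formation with [1,2]-benzyl shift, which is favoured by the weakly basic, acyl-conjugated aryl ether oxygen, a carboxylate (not copper) catalyst and slow addition at low temperature.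

Step 10
Reactants: 13 (2S)-7-(benzyloxy)-6-[2,3-bis(benzyloxy)benzyl]-5-methoxy-2-phenyl-2,3-dihydro-4H-chromen-4-one
Product: 14 (2S)-6-(2,3-dihydroxybenzyl)-5,7-dihydroxy-2-phenyl-2,3-dihydro-4H-chromen-4-one
Conditions: BCl3, C6HMe5, CH2Cl2, –78 → 0 °C; then MeOH, H2O
Reagents that add atoms: none
Why: Lewis-acid ether cleavage should remove the three aryl benzyl ethers at low temperature, with pentamethylbenzene trapping the benzyl cations, and the 5-methyl ether by chelation of boron between O5 and the C4 carbonyl; no base is present, so C2 should keep its configuration.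

**Compound list**

1 | 2',4',6'-trihydroxyacetophenone | CC(=O)c1c(O)cc(O)cc1O | starting material
2 | 1-[2,4-bis(benzyloxy)-6-hydroxyphenyl]ethan-1-one | CC(=O)c1c(O)cc(OCc2ccccc2)cc1OCc1ccccc1 | intermediate
3 | 1-[4,6-bis(benzyloxy)-2-hydroxy-3-iodophenyl]ethan-1-one | CC(=O)c1c(O)c(I)c(OCc2ccccc2)cc1OCc1ccccc1 | intermediate
4 | 1-[4,6-bis(benzyloxy)-3-iodo-2-methoxyphenyl]ethan-1-one | CC(=O)c1c(OC)c(I)c(OCc2ccccc2)cc1OCc1ccccc1 | intermediate
5 | 2,3-dihydroxybenzaldehyde | O=Cc1cccc(O)c1O | starting material
6 | 2,3-bis(benzyloxy)benzaldehyde | O=Cc1cccc(OCc2ccccc2)c1OCc1ccccc1 | intermediate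
7 | [2,3-bis(benzyloxy)phenyl]methanol | OCc1cccc(OCc2ccccc2)c1OCc1ccccc1 | intermediate
8 | 1,2-bis(benzyloxy)-3-(bromomethyl)benzene | BrCc1cccc(OCc2ccccc2)c1OCc1ccccc1 | intermediate
9 | [2,3-bis(benzyloxy)benzyl]zinc bromide (LiCl-solvated, in THF) | Br[Zn]Cc1cccc(OCc2ccccc2)c1OCc1ccccc1 | intermediate (not isolated)
10 | 1-{4,6-bis(benzyloxy)-3-[2,3-bis(benzyloxy)benzyl]-2-methoxyphenyl}ethan-1-one | CC(=O)c1c(OC)c(Cc2cccc(OCc3ccccc3)c2OCc2ccccc2)c(OCc2ccccc2)cc1OCc1ccccc1 | intermediate
11 | 1-{4,6-bis(benzyloxy)-3-[2,3-bis(benzyloxy)benzyl]-2-methoxyphenyl}-4,4,4-trifluorobutane-1,3-dione | O=C(CC(=O)C(F)(F)F)c1c(OC)c(Cc2cccc(OCc3ccccc3)c2OCc2ccccc2)c(OCc2ccccc2)cc1OCc1ccccc1 | intermediate (not isolated)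
12 | 1-{4,6-bis(benzyloxy)-3-[2,3-bis(benzyloxy)benzyl]-2-methoxyphenyl}-2-diazoethan-1-one | [N-]=[N+]=CC(=O)c1c(OC)c(Cc2cccc(OCc3ccccc3)c2OCc2ccccc2)c(OCc2ccccc2)cc1OCc1ccccc1 | intermediate
13 | (2S)-7-(benzyloxy)-6-[2,3-bis(benzyloxy)benzyl]-5-methoxy-2-phenyl-2,3-dihydro-4H-chromen-4-one | O=C1C[C@@H](c2ccccc2)Oc2cc(OCc3ccccc3)c(Cc3cccc(OCc4ccccc4)c3OCc3ccccc3)c(OC)c21 | intermediate
14 | (2S)-6-(2,3-dihydroxybenzyl)-5,7-dihydroxy-2-phenyl-2,3-dihydro-4H-chromen-4-one | O=C1C[C@@H](c2ccccc2)Oc2cc(O)c(Cc3cccc(O)c3O)c(O)c21 | target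

**Count and risks**

Total steps: 10. Longest linear sequence: 7 steps (steps 1, 2, 3, 7, 8, 9, 10; the branch through steps 4, 5, 6 is equally long).

Steps most likely to fail:

1. Step 9. The ether oxygen may attack the carbenoid, forming an oxonium ylide that undergoes [1,2]-benzyl shift to a benzofuranone, and the catalyst may discriminate poorly between the two enantiotopic benzylic hydrogens. The fallback forms the C2–aryl bond instead and sets out from 10. MgBr2·OEt2 (toluene/Et2O, heat) should cleave, by chelation, only the benzyl ether ortho to the acetyl group, giving 1-{4-(benzyloxy)-3-[2,3-bis(benzyloxy)benzyl]-6-hydroxy-2-methoxyphenyl}ethan-1-one F1. Condensation with Me2NCH(OMe)2 gives (E)-1-{4-(benzyloxy)-3-[2,3-bis(benzyloxy)benzyl]-6-hydroxy-2-methoxyphenyl}-3-(dimethylamino)prop-2-en-1-one F2. Acid (HCl, CH2Cl2) closes this to 7-(benzyloxy)-6-[2,3-bis(benzyloxy)benzyl]-5-methoxy-4H-chromen-4-one F3. Enantioselective conjugate addition of phenylboronic acid with Pd(OCOCF3)2 and the enantiomer of the t-BuPyOX ligand that gives (2S) (NH4PF6, H2O, ClCH2CH2Cl, 60 °C) then returns to the route at 13.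

2. Step 10. Released benzyl cations may transfer to ring A or the catechol ring, the methyl ether may cleave slowly, and prolonged Lewis-acid exposure may open the pyranone ring with partial loss of configuration. The fallback sets out from 13 and removes the benzyl groups reductively, so that no benzyl cation forms. Hydrogenolysis (H2, Pd/C, EtOAc/MeOH, rt) should give (2S)-6-(2,3-dihydroxybenzyl)-7-hydroxy-5-methoxy-2-phenyl-2,3-dihydro-4H-chromen-4-one F6. A short chelation-controlled cleavage of the single 5-methyl ether (BCl3, CH2Cl2, –78 → 0 °C) then returns to the route at 14.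

3. Step 7. Transmetalation and reductive elimination at the doubly ortho-substituted, electron-rich aryl iodide may be slow, letting homocoupling of the benzylic zinc reagent and protodeiodination take over. The fallback replaces cross-coupling by classical C-alkylation of the phloroglucinol anion, sets out from 1 and 8, and does not depend on the iodination in step 2. C-benzylation of 1 with 8 (aq. KOH, 0 °C → rt) should give 1-{3-[2,3-bis(benzyloxy)benzyl]-2,4,6-trihydroxyphenyl}ethan-1-one F4. Dibenzylation (BnBr, 2 equiv, K2CO3, acetone) is expected to spare the most hindered, chelated OH next to the new benzyl group, giving 1-{4,6-bis(benzyloxy)-3-[2,3-bis(benzyloxy)benzyl]-2-hydroxyphenyl}ethan-1-one F5. Methylation (MeI, K2CO3, DMF) then returns to the route at 10.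

Further compounds
F1 | step 9 | 1-{4-(benzyloxy)-3-[2,3-bis(benzyloxy)benzyl]-6-hydroxy-2-methoxyphenyl}ethan-1-one | CC(=O)c1c(OC)c(Cc2cccc(OCc3ccccc3)c2OCc2ccccc2)c(OCc2ccccc2)cc1O
F2 | step 9 | (E)-1-{4-(benzyloxy)-3-[2,3-bis(benzyloxy)benzyl]-6-hydroxy-2-methoxyphenyl}-3-(dimethylamino)prop-2-en-1-one | CN(C)/C=C/C(=O)c1c(OC)c(Cc2cccc(OCc3ccccc3)c2OCc2ccccc2)c(OCc2ccccc2)cc1O
F3 | step 9 | 7-(benzyloxy)-6-[2,3-bis(benzyloxy)benzyl]-5-methoxy-4H-chromen-4-one | O=c1ccoc2cc(OCc3ccccc3)c(Cc3cccc(OCc4ccccc4)c3OCc3ccccc3)c(OC)c12
F4 | step 7 | 1-{3-[2,3-bis(benzyloxy)benzyl]-2,4,6-trihydroxyphenyl}ethan-1-one | CC(=O)c1c(O)c(Cc2cccc(OCc3ccccc3)c2OCc2ccccc2)c(O)cc1O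
F5 | step 7 | 1-{4,6-bis(benzyloxy)-3-[2,3-bis(benzyloxy)benzyl]-2-hydroxyphenyl}ethan-1-one | CC(=O)c1c(O)c(Cc2cccc(OCc3ccccc3)c2OCc2ccccc2)c(OCc2ccccc2)cc1OCc1ccccc1
F6 | step 10 | (2S)-6-(2,3-dihydroxybenzyl)-7-hydroxy-5-methoxy-2-phenyl-2,3-dihydro-4H-chromen-4-one | O=C1C[C@@H](c2ccccc2)Oc2cc(O)c(Cc3cccc(O)c3O)c(OC)c21
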